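## The problem

Daucane numbering is used throughout: C1 (quaternary, carries the C15 methyl), C2, C3, C4 (carbinol with the isopropyl group), C5 (ring-fusion CH), C6 (CH–O-acyl), C7, C8 (=C14H2), C9, C10. Ring A is C1–C5, ring B is C1, C5–C10, and β is the face of the C15 methyl group.

The target 31 is a trans-fused hydroazulene with six stereocentres (1S,4R,5S,6S,9R,10S). Ring A carries the quaternary C1 and the tertiary carbinol C4 (β-OH, α-isopropyl); ring B carries three α-oxygen substituents (C6, C9, C10) and the exocyclic C8=C14 alkene. Some centres can be relayed: a substituent at C5 sends a nucleophile to the opposite face of a C4 ketone, and the resulting C4–OH, cis to the C6 arm, can hold a metal together with a C6 aldehyde. The hard relation in ring A is C5 against C1, because the two substituents on C1 (CH3 and a one-carbon oxygenated arm) differ little in size. C9 and C10 have no neighbour to lean on and must be set in, or by, the ring closure. The tertiary C4–OH (dehydration), the allylic C9 carbinol beside the exocyclic alkene (ionisation, migration of the double bond into the ring) and the single ester among four hydroxyls rule out strong acid and late basic steps. What makes the key step possible is the array C10–OH / C9–OH / C8=C14: a 1,2-diol beside a 1,1-disubstituted alkene is what a γ-oxygenated allylmetal leaves when it adds to an aldehyde, and the C10 aldehyde sits on quaternary C1 and cannot enolise.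

## Retrosynthesis

**Ester and diol (31 → 28).** The 3-methylbutanoate is placed on C6 last but one. Acylation needs C9–OH and C10–OH blocked and C4–OH is inert, so the cis-9,10-diol is masked as acetonide 29, acylated to 30 and released with aqueous acetic acid. Tetraol 28 comes from the ring-closure product 27 by one fluoride treatment. This is why every protecting group on 27 is a silyl group: an acetal on the C9 oxygen would need acid next to the allylic system at the end.

**Ring B (27 → 26).** The C9–C10 bond is cut. Cutting C8–C9 (vinyl halide plus aldehyde) would leave C10 and its hydroxyl to be made separately; cutting C9–C10 creates both carbinol centres and the exocyclic alkene in one event. The precursor 26 is a monocyclic trans-1,2-disubstituted cyclopentane: a C10 aldehyde on C1 and a C5 side chain ending in a (Z)-γ-silyloxy allylstannane. The forward reaction must attack through C9 (not C8), use one face of the enol ether and one face of the aldehyde.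

**Stannane and aldehyde (26 → 25 → 22).** The aldehyde is made last from alcohol 25 by a non-acidic oxidation. The C14–Sn bond and the enol ether come from metalation of the allyl silyl ether in 22 α to oxygen and γ-stannylation, the standard entry to (Z)-γ-silyloxy allylstannanes. Fluoride would destroy the silyl enol ether, so the C10 hydroxyl is not protected; it is carried through the metalation as its lithium alkoxide. It is freed beforehand from PMB ether 21 with DDQ, which also removes the benzylic ether protons that would compete with the allylic ones.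

**C6–C7 bond (21 → 20 → 15 + 18).** The side chain is attached by Barbier allylation of β-hydroxy aldehyde 15 with allyl bromide 18 (two steps from 2-methylidenepropane-1,3-diol 16). An open, Felkin-type addition to a C4-silylated aldehyde would favour the wrong C6 epimer. With C4–OH free, a chelate between this hydroxyl and the aldehyde exposes the face of C6 next to H5, which gives 6S. Silylation of both hydroxyls (21) therefore follows the allylation.

**C4 and the C6 aldehyde (15 → 14 → 13).** The aldehyde is kept as a dithiane until the isopropyl group is in place. β-Keto dithiane 13 takes the isopropyl nucleophile anti to the bulky dithianyl group, which gives the 4R carbinol 14. Buffered alkylative hydrolysis then frees 15 without acid.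

**C5–C6 bond (13 → 9 + 12).** A ketone with quaternary C1 would enolise away from C5, so the enolate is taken regiospecifically from the conjugate addition as silyl enol ether 9 and alkylated with dithienium salt 12 (from 1,3-dithiane 10 and trityl salt 11). The electrophile is large, which helps it distinguish CH3 from CH2OPMB on C1. The new centre stays epimerisable.

**C1 (9 → 7 → 3 + 4).** The quaternary centre is set by enantioselective copper-catalysed addition of Me3Al to enone 7, which already carries C10 as a PMB-oxymethyl group. Adding the methyl group last keeps C10 at the alcohol oxidation level from the start. Enone 7 comes from 3-ethoxycyclopent-2-en-1-one 4 and stannane 3 (from alcohol 1 and iodide 2).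

## Roads not taken

**Alternative 1:** cut C1–C15 and C5–C6 in one three-component step. A methylcopper reagent adds to the dioxolanyl enone A3 and the enolate is trapped by 3-bromobut-3-enal A2 to give A1, which already holds C1, C5, C6, the C9/C10 oxygens (as an acetonide from the chiral pool) and a C8 vinyl bromide for a later C8–C9 closure.
- Merits: very convergent. The branched dioxolane differentiates the faces at C5 better than the CH2OPMB group of the chosen route, and C10 is fixed before any ring is closed.
- Weak points: the methyl face at C1 depends on 1,2-induction from an exocyclic stereocentre. The aldol has to control C6 with an E-enolate and an aldehyde that isomerises readily into conjugation. The later seven-membered closure must still set C9, and the acetonide must be opened regioselectively.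
- Comparison: this road is shorter to ring A and safer at C5. The chosen plan sets against it a reagent-controlled C1, a chelation-controlled C6, and a ring closure that delivers C9, C10 and the alkene together.

**Alternative 2:** cut C1–C5 across a ten-membered ring. Acid opens a C1–C10 epoxide of a cyclodecadiene at C1, the C4=C5 alkene attacks across the ring, and water traps the C4 cation to give A4, two steps from the target.
- Merits: unmatched brevity after the key step; both rings, C1, C5, C4 and C10 come from one cationic cascade.
- Weak points: the macrocyclic epoxy diene with its C6 and C9 stereocentres is itself a demanding target. The outcome depends on the reacting conformer of a flexible ring. Capture of a tertiary cation by water on the required β face competes with elimination and hydride shifts. The exocyclic alkene and the allylic C9 ether sit in the acid.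
- Comparison: the chosen plan is far longer after ring closure, but each of its stereocentres has a named controlling element, and the only acid it uses is aqueous acetic acid.

**Alternative 3:** cut C7–C8 and C1–C10 by a (4+3) annulation. A rhodium vinylcarbenoid cyclopropanates the ethoxyvinyl group of a cyclopentenyl diene and the divinylcyclopropane rearranges (Cope) to cycloheptadiene A5.
- Merits: ring B, quaternary C1 and C10 are formed catalytically in one step, with asymmetric induction from a chiral dirhodium carboxylate, early in the route.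
- Weak points: A5 is far from the target in oxidation pattern. C14 arrives as an ester on an endocyclic alkene and must become the exocyclic methylene. C9 oxygen is absent. C5, C6 and C4 all remain to be set by reductions and additions. The Cope step must form a quaternary centre from a tetrasubstituted diene terminus.
- Comparison: this road builds the carbon skeleton faster. The chosen plan needs more steps before ring closure but lands on the exact functional pattern of ring B, so the endgame is protecting-group chemistry only.

Key step: step 15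

Assumption: metalation of the 2-substituted allyl silyl ether in 22 is taken to give the (Z)-silyloxyallyl anion and stannylation at the γ terminus, as it does for the parent allyl silyl ether.

**Step 1**
Reactants: 1 (4-methoxyphenyl)methanol; 2 tributyl(iodomethyl)stannane
Product: 3 tributyl{[(4-methoxybenzyl)oxy]methyl}stannane
Conditions: NaH, THF/DMF, 0 °C → rt
Reagents that add atoms: none
Why: Williamson etherification; the sodium alkoxide displaces iodide from an unhindered primary carbon.

**Step 2**
Reactants: 3 tributyl{[(4-methoxybenzyl)oxy]methyl}stannane; 4 3-ethoxycyclopent-2-en-1-one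
Product: 7 3-{[(4-methoxybenzyl)oxy]methyl}cyclopent-2-en-1-one, via alkoxymethyllithium 5 (not isolated), via lithium alkoxide adduct 6 (not isolated)
Conditions: n-BuLi, THF, –78 °C; add 4; then 1 M HCl, 0 °C
Reagents that add atoms: water (O)
Why: Tin–lithium exchange gives an α-alkoxymethyllithium that adds 1,2 to the vinylogous ester; acid hydrolysis with loss of ethanol and water transposes the carbonyl (Stork–Danheiser sequence).

**Step 3**
Reactants: 7 3-{[(4-methoxybenzyl)oxy]methyl}cyclopent-2-en-1-one
Product: 9 (S)-[(3-{[(4-methoxybenzyl)oxy]methyl}-3-methylcyclopent-1-en-1-yl)oxy]trimethylsilane, via dimethylaluminium enolate 8 (not isolated)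
Conditions: Me3Al, Cu(OTf)2 (5 mol %), chiral sulfonate-bearing imidazolinium salt pretreated with Ag2O (carbene ligand, 5 mol %), THF, –78 °C; then TMSOTf, –78 → –20 °C
Reagents that add atoms: trimethylaluminium (C[Al](C)C); trimethylsilyl trifluoromethanesulfonate (C[Si](C)(C)OS(=O)(=O)C(F)(F)F)
Why: Copper-catalysed enantioselective conjugate addition of Me3Al to a β-substituted cyclopentenone builds quaternary C1, the ligand enantiomer being chosen for the 1S centre. Silylation of the aluminium enolate fixes the enolate at C5, which deprotonation of the ketone would not do.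

**Step 4**
Reactants: 10 1,3-dithiane; 11 triphenylcarbenium tetrafluoroborate
Product: 12 1,3-dithian-2-ylium tetrafluoroborate
Conditions: CH2Cl2, reflux; precipitate with Et2O
Reagents that add atoms: none
Why: Hydride abstraction from C2 of the dithiane by the trityl cation gives the sulfur-stabilised carbenium salt.

**Step 5**
Reactants: 9 (S)-[(3-{[(4-methoxybenzyl)oxy]methyl}-3-methylcyclopent-1-en-1-yl)oxy]trimethylsilane; 12 1,3-dithian-2-ylium tetrafluoroborate
Product: 13 (2R,3S)-2-(1,3-dithian-2-yl)-3-{[(4-methoxybenzyl)oxy]methyl}-3-methylcyclopentan-1-one (dithianyl group cis to the methyl group)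
Conditions: CH2Cl2, –78 °C; aq. NaHCO3
Reagents that add atoms: none
Why: Mukaiyama-type alkylation of a silyl enol ether by a dithio-stabilised carbenium ion. The bulky cation should approach C5 past the C1 methyl group and not past the CH2OPMB group, and no metal is present to be chelated by the ether oxygen. The new centre stays epimerisable, so the isomer with the dithianyl group cis to methyl can be enriched.

**Step 6**
Reactants: 13 (2R,3S)-2-(1,3-dithian-2-yl)-3-{[(4-methoxybenzyl)oxy]methyl}-3-methylcyclopentan-1-one
Product: 14 (1R,2R,3S)-2-(1,3-dithian-2-yl)-3-{[(4-methoxybenzyl)oxy]methyl}-3-methyl-1-(propan-2-yl)cyclopentan-1-ol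
Conditions: iPrMgCl, CeCl3, THF, –78 → 0 °C; aq. NH4Cl
Reagents that add atoms: isopropylmagnesium chloride (CC(C)[Mg]Cl)
Why: Organocerium addition, whose low basicity suppresses enolisation and reduction of the hindered ketone. The nucleophile enters anti to the dithianyl group on C5, so the C4 hydroxyl ends cis to the future C6 arm (4R).

**Step 7**
Reactants: 14 (1R,2R,3S)-2-(1,3-dithian-2-yl)-3-{[(4-methoxybenzyl)oxy]methyl}-3-methyl-1-(propan-2-yl)cyclopentan-1-ol
Product: 15 (1R,2R,5S)-2-hydroxy-5-{[(4-methoxybenzyl)oxy]methyl}-5-methyl-2-(propan-2-yl)cyclopentane-1-carbaldehyde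
Conditions: MeI, CaCO3, MeCN/H2O (9:1), 40 °C; used crude
Reagents that add atoms: water (O)
Why: Alkylative hydrolysis of the dithiane under buffered, near-neutral conditions frees the aldehyde without the acid that would dehydrate a β-hydroxy aldehyde; PMB ether and tertiary alcohol are untouched.

**Step 8**
Reactants: 16 2-methylidenepropane-1,3-diol
Product: 17 2-({[tert-butyl(dimethyl)silyl]oxy}methyl)prop-2-en-1-ol
Conditions: NaH (1.0 equiv), THF, 0 °C; TBSCl
Reagents that add atoms: tert-butyldimethylsilyl chloride (CC(C)(C)[Si](C)(C)Cl)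
Why: Monosilylation of a symmetrical diol through its monosodium alkoxide.

**Step 9**
Reactants: 17 2-({[tert-butyl(dimethyl)silyl]oxy}methyl)prop-2-en-1-ol
Product: 18 {[2-(bromomethyl)prop-2-en-1-yl]oxy}(tert-butyl)dimethylsilane
Conditions: CBr4, PPh3, CH2Cl2, 0 °C
Reagents that add atoms: carbon tetrabromide (BrC(Br)(Br)Br)
Why: Appel bromination of a primary allylic alcohol under neutral conditions that spare the silyl ether.

**Step 10**
Reactants: 15 (1R,2R,5S)-2-hydroxy-5-{[(4-methoxybenzyl)oxy]methyl}-5-methyl-2-(propan-2-yl)cyclopentane-1-carbaldehyde; 18 {[2-(bromomethyl)prop-2-en-1-yl]oxy}(tert-butyl)dimethylsilane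
Product: 20 (1R,2S,3S)-2-[(1S)-3-({[tert-butyl(dimethyl)silyl]oxy}methyl)-1-hydroxybut-3-en-1-yl]-3-{[(4-methoxybenzyl)oxy]methyl}-3-methyl-1-(propan-2-yl)cyclopentan-1-ol, via allylindium dibromide 19 (not isolated)
Conditions: In powder, THF/H2O (1:1), rt
Reagents that add atoms: none
Why: Barbier-type indium allylation, which tolerates free hydroxyl groups. The C4 hydroxyl and the aldehyde oxygen should bind indium in a six-membered chelate cis-fused to ring A (Cram-chelate model), with isopropyl equatorial. The allyl group then adds to the face of C6 flanked by H5 and away from C1 and C3, which gives the 6S carbinol.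

**Step 11**
Reactants: 20 (1R,2S,3S)-2-[(1S)-3-({[tert-butyl(dimethyl)silyl]oxy}methyl)-1-hydroxybut-3-en-1-yl]-3-{[(4-methoxybenzyl)oxy]methyl}-3-methyl-1-(propan-2-yl)cyclopentan-1-ol
Product: 21 bis(triethylsilyl) ether of 20 (triethylsilyl on the C4 and C6 oxygens; TBS and PMB ethers unchanged)
Conditions: TESOTf, 2,6-lutidine, CH2Cl2, –78 → 0 °C
Reagents that add atoms: triethylsilyl trifluoromethanesulfonate (CC[Si](CC)(CC)OS(=O)(=O)C(F)(F)F)
Why: The silyl triflate silylates the secondary and the hindered tertiary hydroxyl in one operation.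

**Step 12**
Reactants: 21 bis(triethylsilyl) ether of 20
Product: 22 {(1S,2S,3R)-2-[(1S)-3-({[tert-butyl(dimethyl)silyl]oxy}methyl)-1-[(triethylsilyl)oxy]but-3-en-1-yl]-1-methyl-3-(propan-2-yl)-3-[(triethylsilyl)oxy]cyclopentyl}methanol
Conditions: DDQ, CH2Cl2/pH 7 buffer (10:1), 0 °C
Reagents that add atoms: none
Why: Oxidative cleavage of the PMB ether leaves silyl ethers and the 1,1-disubstituted alkene alone; it is done before the metalation because benzylic ether protons would compete with the allylic ones.

**Step 13**
Reactants: 22 {(1S,2S,3R)-2-[(1S)-3-({[tert-butyl(dimethyl)silyl]oxy}methyl)-1-[(triethylsilyl)oxy]but-3-en-1-yl]-1-methyl-3-(propan-2-yl)-3-[(triethylsilyl)oxy]cyclopentyl}methanol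
Product: 25 {(1S,2S,3R)-2-[(1S,3Z)-4-{[tert-butyl(dimethyl)silyl]oxy}-3-[(tributylstannyl)methyl]-1-[(triethylsilyl)oxy]but-3-en-1-yl]-1-methyl-3-(propan-2-yl)-3-[(triethylsilyl)oxy]cyclopentyl}methanol, via lithium alkoxide 23 (not isolated), via dilithio species 24 (not isolated)
Conditions: n-BuLi (1.0 equiv), THF, –78 °C; s-BuLi (1.5 equiv), HMPA, –78 °C; Bu3SnCl, –78 °C; H2O
Reagents that add atoms: tributyltin chloride (CCCC[Sn](Cl)(CCCC)CCCC)
Why: The lithium alkoxide protects the C10 hydroxyl; s-BuLi then removes an allylic proton α to the silyloxy group. The oxyallyl anion, with oxygen cis to the C14 terminus, is stannylated at C14 to give the (Z)-γ-silyloxy allylstannane.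

**Step 14**
Reactants: 25 (Z)-allylstannane alcohol from step 13
Product: 26 (1S,2S,3R)-2-[(1S,3Z)-4-{[tert-butyl(dimethyl)silyl]oxy}-3-[(tributylstannyl)methyl]-1-[(triethylsilyl)oxy]but-3-en-1-yl]-1-methyl-3-(propan-2-yl)-3-[(triethylsilyl)oxy]cyclopentane-1-carbaldehyde
Conditions: SO3·pyridine, DMSO, iPr2NEt, CH2Cl2, 0 °C; chromatography on Et3N-treated silica
Reagents that add atoms: none
Why: Parikh–Doering oxidation is non-acidic and spares the allylstannane and the silyl enol ether; the neopentyl aldehyde cannot enolise.

**Step 15**
Reactants: 26 (Z)-allylstannane aldehyde from step 14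
Product: 27 (1S,4R,5S,6S,9R,10S)-9-{[tert-butyl(dimethyl)silyl]oxy}-4,6-bis[(triethylsilyl)oxy]dauc-8(14)-en-10-ol
Conditions: MgBr2·OEt2 (3 equiv), CH2Cl2, –40 → 0 °C; aq. NaHCO3
Reagents that add atoms: none
Why: The magnesium-complexed C10 aldehyde is attacked by C9, the γ carbon of the allylstannane, anti to tin; the C14–Sn bond stabilises the charge developing at C8 and then breaks, leaving C8=C14 (intramolecular SE2' allylation). The closest known reactions are Lewis acid-promoted intramolecular additions of γ-oxygenated allylstannanes to aldehydes (cyclic ethers, macrocycles) and cyclisations of aldehydes carrying a 2-(stannylmethyl)alkenyl group to methylenecycloalkanols. Ring B closes in a seven-membered mode that is exo with respect to the carbonyl group; C8 and C9 of the nucleophile lie in the new ring and the double bond ends outside it. C9 is set by the (Z) geometry together with the ring: the silyloxy group is cis to C14 and stays pseudo-equatorial, the tether carbon C7 is cis to H9, and the closures compatible with the trans C1/C5 arms that keep the forming bond staggered use the enol ether face that gives 9R. C10 is set by the aldehyde rotamer: the synclinal arrangement, with the carbonyl oxygen pseudo-axial, anti to the C1 methyl group and with only H5 as 1,3-partner, gives the 9,10-cis diol (10S), whereas the antiperiplanar arrangement would give the trans isomer. The step therefore needs regioselectivity for C9 over C8 and selectivity for the synclinal arrangement. The first is secured by the C–Sn bond, which makes C9 the nucleophilic terminus, and by the fact that attack through C8 would build a quaternary centre. The second rests on the synclinal preference usual for intramolecular allylstannane additions and is the less certain of the two.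

**Step 16**
Reactants: 27 hydroazulene silyl ether from step 15
Product: 28 (1S,4R,5S,6S,9R,10S)-dauc-8(14)-ene-4,6,9,10-tetraol
Conditions: TBAF, THF, 0 → 40 °C
Reagents that add atoms: none
Why: Fluoride cleaves all three silyl ethers in one operation under non-acidic conditions; any silyl migration between the C9 and C10 oxygens in step 15 is without consequence.

**Step 17**
Reactants: 28 (1S,4R,5S,6S,9R,10S)-dauc-8(14)-ene-4,6,9,10-tetraol
Product: 29 9,10-O-isopropylidene derivative of 28
Conditions: 2,2-dimethoxypropane (1.5 equiv), PPTS (cat.), CH2Cl2, 0 °C → rt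
Reagents that add atoms: 2,2-dimethoxypropane (COC(C)(C)OC)
Why: Acetone ketals form preferentially as five-membered dioxolanes on cis-vicinal diols; the 4,6-diol with its tertiary hydroxyl would need a six-membered ketal and reacts more slowly.

**Step 18**
Reactants: 29 9,10-O-isopropylidene derivative of 28
Product: 30 6-O-(3-methylbutanoyl) derivative of 29
Conditions: 3-methylbutanoyl chloride, pyridine, DMAP (cat.), CH2Cl2, 0 °C → rt
Reagents that add atoms: 3-methylbutanoyl chloride (CC(C)CC(=O)Cl)
Why: DMAP-catalysed acylation of the only free secondary hydroxyl; the tertiary C4 hydroxyl does not react.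

**Step 19**
Reactants: 30 6-O-(3-methylbutanoyl) derivative of 29
Product: 31 (1S,4R,5S,6S,9R,10S)-4,9,10-trihydroxydauc-8(14)-en-6-yl 3-methylbutanoate (CNP0204264.1)
Conditions: AcOH/H2O (4:1), 40 °C
Reagents that add atoms: none
Why: Mild aqueous acid hydrolyses the dioxolane without touching the ester, the tertiary alcohol or the exocyclic alkene.

**Compound list**

1 | (4-methoxyphenyl)methanol | COc1ccc(CO)cc1 | starting material
2 | tributyl(iodomethyl)stannane | CCCC[Sn](CCCC)(CCCC)CI | starting material
3 | tributyl{[(4-methoxybenzyl)oxy]methyl}stannane | CCCC[Sn](CCCC)(CCCC)COCc1ccc(OC)cc1 | intermediate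
4 | 3-ethoxycyclopent-2-en-1-one | CCOC1=CC(=O)CC1 | starting material
5 | {[(4-methoxybenzyl)oxy]methyl}lithium (not isolated) | [Li]COCc1ccc(OC)cc1 | intermediate
6 | lithium 3-ethoxy-1-{[(4-methoxybenzyl)oxy]methyl}cyclopent-2-en-1-olate (not isolated) | CCOC1=CC(O[Li])(COCc2ccc(OC)cc2)CC1 | intermediate
7 | 3-{[(4-methoxybenzyl)oxy]methyl}cyclopent-2-en-1-one | O=C1C=C(COCc2ccc(OC)cc2)CC1 | intermediate
8 | (S)-dimethylaluminium enolate of 3-{[(4-methoxybenzyl)oxy]methyl}-3-methylcyclopentanone (not isolated) | C[Al](C)OC1=C[C@@](C)(COCc2ccc(OC)cc2)CC1 | intermediate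
9 | (S)-[(3-{[(4-methoxybenzyl)oxy]methyl}-3-methylcyclopent-1-en-1-yl)oxy]trimethylsilane | C[Si](C)(C)OC1=C[C@@](C)(COCc2ccc(OC)cc2)CC1 | intermediate
10 | 1,3-dithiane | C1CSCSC1 | starting material
11 | triphenylcarbenium tetrafluoroborate | F[B-](F)(F)F.c1ccc(cc1)[C+](c1ccccc1)c1ccccc1 | starting material
12 | 1,3-dithian-2-ylium tetrafluoroborate | C1CSC=[S+]C1.F[B-](F)(F)F | intermediate
13 | (2R,3S)-2-(1,3-dithian-2-yl)-3-{[(4-methoxybenzyl)oxy]methyl}-3-methylcyclopentan-1-one | S1CCCSC1[C@@H]2[C@](C)(CCC2=O)COCc1ccc(OC)cc1 | intermediate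
14 | (1R,2R,3S)-2-(1,3-dithian-2-yl)-3-{[(4-methoxybenzyl)oxy]methyl}-3-methyl-1-(propan-2-yl)cyclopentan-1-ol | S1CCCSC1[C@@H]2[C@](C)(CC[C@@]2(O)C(C)C)COCc1ccc(OC)cc1 | intermediate
15 | (1R,2R,5S)-2-hydroxy-5-{[(4-methoxybenzyl)oxy]methyl}-5-methyl-2-(propan-2-yl)cyclopentane-1-carbaldehyde | O=C[C@@H]2[C@](C)(CC[C@@]2(O)C(C)C)COCc1ccc(OC)cc1 | intermediate
16 | 2-methylidenepropane-1,3-diol | C=C(CO)CO | starting material
17 | 2-({[tert-butyl(dimethyl)silyl]oxy}methyl)prop-2-en-1-ol | C=C(CO)CO[Si](C)(C)C(C)(C)C | intermediate
18 | {[2-(bromomethyl)prop-2-en-1-yl]oxy}(tert-butyl)dimethylsilane | C=C(CBr)CO[Si](C)(C)C(C)(C)C | intermediate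
19 | allylindium reagent from 18, written as [2-({[tert-butyl(dimethyl)silyl]oxy}methyl)prop-2-en-1-yl]indium dibromide (not isolated) | C=C(C[In](Br)Br)CO[Si](C)(C)C(C)(C)C | intermediate
20 | (1R,2S,3S)-2-[(1S)-3-({[tert-butyl(dimethyl)silyl]oxy}methyl)-1-hydroxybut-3-en-1-yl]-3-{[(4-methoxybenzyl)oxy]methyl}-3-methyl-1-(propan-2-yl)cyclopentan-1-ol | C=C(CO[Si](C)(C)C(C)(C)C)C[C@H](O)[C@@H]2[C@](C)(CC[C@@]2(O)C(C)C)COCc1ccc(OC)cc1 | intermediate
21 | bis(triethylsilyl) ether of 20 (C4 and C6 oxygens) | C=C(CO[Si](C)(C)C(C)(C)C)C[C@H](O[Si](CC)(CC)CC)[C@@H]2[C@](C)(CC[C@@]2(O[Si](CC)(CC)CC)C(C)C)COCc1ccc(OC)cc1 | intermediate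
22 | {(1S,2S,3R)-2-[(1S)-3-({[tert-butyl(dimethyl)silyl]oxy}methyl)-1-[(triethylsilyl)oxy]but-3-en-1-yl]-1-methyl-3-(propan-2-yl)-3-[(triethylsilyl)oxy]cyclopentyl}methanol | C=C(CO[Si](C)(C)C(C)(C)C)C[C@H](O[Si](CC)(CC)CC)[C@@H]2[C@](C)(CC[C@@]2(O[Si](CC)(CC)CC)C(C)C)CO | intermediate
23 | lithium alkoxide of 22 (not isolated) | C=C(CO[Si](C)(C)C(C)(C)C)C[C@H](O[Si](CC)(CC)CC)[C@@H]2[C@](C)(CC[C@@]2(O[Si](CC)(CC)CC)C(C)C)CO[Li] | intermediate
24 | dilithio species: lithium alkoxide of 22 lithiated at the allylic carbon bearing the TBS-oxy group (not isolated) | C=C(C([Li])O[Si](C)(C)C(C)(C)C)C[C@H](O[Si](CC)(CC)CC)[C@@H]2[C@](C)(CC[C@@]2(O[Si](CC)(CC)CC)C(C)C)CO[Li] | intermediate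
25 | {(1S,2S,3R)-2-[(1S,3Z)-4-{[tert-butyl(dimethyl)silyl]oxy}-3-[(tributylstannyl)methyl]-1-[(triethylsilyl)oxy]but-3-en-1-yl]-1-methyl-3-(propan-2-yl)-3-[(triethylsilyl)oxy]cyclopentyl}methanol | CCCC[Sn](CCCC)(CCCC)C/C(=C\O[Si](C)(C)C(C)(C)C)C[C@H](O[Si](CC)(CC)CC)[C@@H]2[C@](C)(CC[C@@]2(O[Si](CC)(CC)CC)C(C)C)CO | intermediate
26 | (1S,2S,3R)-2-[(1S,3Z)-4-{[tert-butyl(dimethyl)silyl]oxy}-3-[(tributylstannyl)methyl]-1-[(triethylsilyl)oxy]but-3-en-1-yl]-1-methyl-3-(propan-2-yl)-3-[(triethylsilyl)oxy]cyclopentane-1-carbaldehyde | CCCC[Sn](CCCC)(CCCC)C/C(=C\O[Si](C)(C)C(C)(C)C)C[C@H](O[Si](CC)(CC)CC)[C@@H]2[C@](C)(CC[C@@]2(O[Si](CC)(CC)CC)C(C)C)C=O | intermediate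
27 | (1S,4R,5S,6S,9R,10S)-9-{[tert-butyl(dimethyl)silyl]oxy}-4,6-bis[(triethylsilyl)oxy]dauc-8(14)-en-10-ol | C=C1C[C@H](O[Si](CC)(CC)CC)[C@@H]2[C@](C)(CC[C@@]2(O[Si](CC)(CC)CC)C(C)C)[C@H](O)[C@@H]1O[Si](C)(C)C(C)(C)C | intermediate
28 | (1S,4R,5S,6S,9R,10S)-dauc-8(14)-ene-4,6,9,10-tetraol | C=C1C[C@H](O)[C@@H]2[C@](C)(CC[C@@]2(O)C(C)C)[C@H](O)[C@@H]1O | intermediate
29 | 9,10-O-isopropylidene derivative of 28 | C=C1C[C@H](O)[C@@H]2[C@](C)(CC[C@@]2(O)C(C)C)[C@H](OC(C)(C)O3)[C@@H]13 | intermediate
30 | 6-O-(3-methylbutanoyl) derivative of 29 | C=C1C[C@H](OC(=O)CC(C)C)[C@@H]2[C@](C)(CC[C@@]2(O)C(C)C)[C@H](OC(C)(C)O3)[C@@H]13 | intermediate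
31 | (1S,4R,5S,6S,9R,10S)-4,9,10-trihydroxydauc-8(14)-en-6-yl 3-methylbutanoate | C=C1C[C@H](OC(=O)CC(C)C)[C@@H]2[C@](C)(CC[C@@]2(O)C(C)C)[C@H](O)[C@@H]1O | target

**Step count and uncertain steps**

Total: 19 steps. Longest linear sequence: 16 steps (steps 1–3, 5–7, 10–19); step 4 and steps 8–9 are side branches.

**Step 15 (key step).** The most likely failure is poor facial selectivity at the aldehyde: closure through the antiperiplanar arrangement (carbonyl oxygen pseudo-equatorial) would give the 9,10-trans isomer, because the steric difference between the two aldehyde rotamers is small in a seven-membered transition state. A second risk is attack through C8 of the enol ether in place of C9. The fallback sets out from 26 and corrects C10 after the ring is closed. The cyclisation is run as before and the 10-epimeric alcohol F1 is accepted. F1 is oxidised with Dess–Martin periodinane and pyridine to the C10 ketone F2. F2 is reduced with LiBH(s-Bu)3 at –78 °C from the β face, which carries only the C1 methyl group and H9, while the α face is screened by the C9 silyloxy group and ring A. This returns 27, and both C10 epimers converge on it.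

**Step 13.** The most likely failure is incomplete or misdirected metalation caused by aggregation with the lithium alkoxide, with 1,2-migration of silicon from oxygen to carbon in the silyloxyallyl anion as a second drain. The fallback sets out from 22 and replaces the alkoxide by a temporary silyl ether. TMSCl and Et3N give the trimethylsilyl ether F3. The same s-BuLi/HMPA metalation and Bu3SnCl quench give the stannane F4. K2CO3 in MeOH at 0 °C removes the primary trimethylsilyl group and returns 25.

**Step 5.** The most likely failure is insufficient discrimination between the methyl and the CH2OPMB group on C1 during the approach of the electrophile, since the two differ only moderately in size. The fallback gives up kinetic control: the reaction is run from 9 as before, the separated C5 epimer F5 is equilibrated through its enol with DBU in toluene and re-separated, and the material returns to 13.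

**Step 6.** The most likely failure is enolisation or β-hydride reduction outrunning addition of the branched nucleophile to a ketone flanked by the dithianyl group. The fallback sets out from 13 and uses the smaller sp2 nucleophile CH2=C(CH3)MgBr with CeCl3 to give the isopropenyl carbinol F6. Diimide, from 2-nitrobenzenesulfonyl hydrazide and Et3N, is not poisoned by sulfur and saturates the alkene, returning 14.

**Step 10.** The most likely failure is erosion of the C6 selectivity because the chelate is not held in the aqueous medium; the open, Felkin-type addition favours the 6-epimer. The fallback sets out from 15 and inverts the carbinol after the fact. The separated 6-epimeric diol F7 undergoes Mitsunobu inversion with 4-nitrobenzoic acid, PPh3 and DIAD to give the ester F8 (the tertiary hydroxyl does not react). K2CO3 in MeOH cleaves the ester and returns 20.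

**Further compounds**

F1 | step 15 | (1S,4R,5S,6S,9R,10R)-9-{[tert-butyl(dimethyl)silyl]oxy}-4,6-bis[(triethylsilyl)oxy]dauc-8(14)-en-10-ol (10-epimer of 27) | C=C1C[C@H](O[Si](CC)(CC)CC)[C@@H]2[C@](C)(CC[C@@]2(O[Si](CC)(CC)CC)C(C)C)[C@@H](O)[C@@H]1O[Si](C)(C)C(C)(C)C
F2 | step 15 | (1S,4R,5S,6S,9R)-9-{[tert-butyl(dimethyl)silyl]oxy}-4,6-bis[(triethylsilyl)oxy]dauc-8(14)-en-10-one | C=C1C[C@H](O[Si](CC)(CC)CC)[C@@H]2[C@](C)(CC[C@@]2(O[Si](CC)(CC)CC)C(C)C)C(=O)[C@@H]1O[Si](C)(C)C(C)(C)C
F3 | step 13 | trimethylsilyl ether of 22 (C10 oxygen) | C=C(CO[Si](C)(C)C(C)(C)C)C[C@H](O[Si](CC)(CC)CC)[C@@H]2[C@](C)(CC[C@@]2(O[Si](CC)(CC)CC)C(C)C)CO[Si](C)(C)C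
F4 | step 13 | trimethylsilyl ether of 25 (C10 oxygen) | CCCC[Sn](CCCC)(CCCC)C/C(=C\O[Si](C)(C)C(C)(C)C)C[C@H](O[Si](CC)(CC)CC)[C@@H]2[C@](C)(CC[C@@]2(O[Si](CC)(CC)CC)C(C)C)CO[Si](C)(C)C
F5 | step 5 | (2S,3S)-2-(1,3-dithian-2-yl)-3-{[(4-methoxybenzyl)oxy]methyl}-3-methylcyclopentan-1-one (C5 epimer of 13) | S1CCCSC1[C@H]2[C@](C)(CCC2=O)COCc1ccc(OC)cc1
F6 | step 6 | (1S,2R,3S)-2-(1,3-dithian-2-yl)-3-{[(4-methoxybenzyl)oxy]methyl}-3-methyl-1-(prop-1-en-2-yl)cyclopentan-1-ol | S1CCCSC1[C@@H]2[C@](C)(CC[C@@]2(O)C(C)=C)COCc1ccc(OC)cc1
F7 | step 10 | (1R,2S,3S)-2-[(1R)-3-({[tert-butyl(dimethyl)silyl]oxy}methyl)-1-hydroxybut-3-en-1-yl]-3-{[(4-methoxybenzyl)oxy]methyl}-3-methyl-1-(propan-2-yl)cyclopentan-1-ol (C6 epimer of 20) | C=C(CO[Si](C)(C)C(C)(C)C)C[C@@H](O)[C@@H]2[C@](C)(CC[C@@]2(O)C(C)C)COCc1ccc(OC)cc1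
F8 | step 10 | 6-O-(4-nitrobenzoyl) derivative of 20 | C=C(CO[Si](C)(C)C(C)(C)C)C[C@H](OC(=O)c1ccc(cc1)[N+](=O)[O-])[C@@H]2[C@](C)(CC[C@@]2(O)C(C)C)COCc1ccc(OC)cc1
A1 | alternative 1 | 2-(3-bromo-1-hydroxybut-3-en-1-yl)-3-(2,2-dimethyl-1,3-dioxolan-4-yl)-3-methylcyclopentan-1-one (aldol adduct) | C=C(Br)C[C@H](O)[C@@H]2[C@](C)(CCC2=O)[C@H](OC(C)(C)O3)C3
A2 | alternative 1 | 3-bromobut-3-enal | C=C(Br)CC=O
A3 | alternative 1 | 3-(2,2-dimethyl-1,3-dioxolan-4-yl)cyclopent-2-en-1-one | O=C1C=C(CC1)[C@H](OC(C)(C)O2)C2
A4 | alternative 2 | (1S,4R,5S,6S,9R,10S)-6,9-bis{[tert-butyl(dimethyl)silyl]oxy}dauc-8(14)-ene-4,10-diol | C=C1C[C@H](O[Si](C)(C)C(C)(C)C)[C@@H]2[C@](C)(CC[C@@]2(O)C(C)C)[C@H](O)[C@@H]1O[Si](C)(C)C(C)(C)C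
A5 | alternative 3 | bicyclic cycloheptadiene methyl ester with C6 ethyl enol ether, C10 silyl ether and C4 ketone | COC(=O)C=1CC(OCC)=C2[C@](C)(CCC2=O)[C@H](O[Si](C)(C)C(C)(C)C)C=1
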